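**Plan**
- **Retrosynthesis:** cut C3–C4′ (aldol), then O–C4 and C15–C15′ (hetero-Diels–Alder), which gives two molecules of dehydrozaluzanin C. Remove C3=O, C13 and C14, cut O–C6 and C4–C5 of the guaianolide together, and finally take C1 out of ring B to reach a cyclohexanone.
- **Enabling feature:** in each half, lactone ring C and cyclopentane ring A meet in the array O–C6–C5–C4(=C15H2). C6 is γ to the C12 carboxyl and C5 is next to the exocyclic-methylene carbon. This is the retron of a 5-exo-dig 1,6-enyne cyclisation terminated by a carboxylic acid.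
- **Forward order:** cyclohexanone, then one-carbon ring expansion to ring B, then the C2–C15 side chain. The cascade closes rings A and C together. C14, C13 and the C3 oxygen follow, then dimerisation, and the central cyclopentane closes by aldol addition.
- **Stereochemistry:** C7 comes from a chiral lithium amide. C1 is set by protonation under control of C7. C5 and C6 arise from the stereospecific anti addition of the cascade. C4, C3 and C4′ are set by substrate control in the dimer.

Key step: step 6

Remark: guaiane numbering (C1–C15, primed for the second half) is used throughout. β is the face that carries the C7 side chain.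
Assumption: the sense of induction of the chiral lithium amide is taken from its behaviour with other 4-substituted cyclohexanones. If it proves opposite, the (R,R)-amine is used.
Assumption: C4′ of 21 is an enolisable centre and is drawn without configuration, because both epimers converge in step 13.

**Step 1**
Reactants: 1 ethyl 2-(4-oxocyclohexyl)acetate
Product: 3 ethyl 2-[(1R)-4-(trimethylsilyloxy)cyclohex-3-en-1-yl]acetate, via lithium enolate 2 (not isolated)
Conditions: (S,S)-bis(1-phenylethyl)amine, n-BuLi, THF, −78 °C; Me3SiCl (internal quench), then 1, −100 °C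
Reagents that add atoms: chlorotrimethylsilane C[Si](C)(C)Cl; n-butyllithium [Li]CCCC (lithium, kept only in 2)
Why: Enantiotopic-group-selective deprotonation of a 4-substituted cyclohexanone by a C2-symmetric chiral lithium amide with internal silyl quench is faster than ester enolisation and makes the future C7 a stereocentre of (R) configuration.

**Step 2**
Reactants: 3 ethyl 2-[(1R)-4-(trimethylsilyloxy)cyclohex-3-en-1-yl]acetate
Product: 5 ethyl 2-[(1R)-4-bromo-5-oxocyclohept-3-en-1-yl]acetate, via dibromocyclopropane 4 (not isolated)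
Conditions: CHBr3, KOtBu, pentane, −25 °C to rt; then PhMe, 110 °C
Reagents that add atoms: bromoform BrC(Br)Br
Why: Dibromocarbene cyclopropanation of the electron-rich silyl enol ether and thermal electrocyclic opening of the siloxy-gem-dibromocyclopropane insert C1 between C10 and C5 and give the 2-bromo enone, with both cyclopropane diastereomers converging and C7 untouched.

**Step 3**
Reactants: 5 ethyl 2-[(1R)-4-bromo-5-oxocyclohept-3-en-1-yl]acetate; 6 (4-bromobut-1-yn-1-yl)trimethylsilane
Product: 8 ethyl 2-[(1R)-5-oxo-4-[4-(trimethylsilyl)but-3-yn-1-yl]cyclohept-3-en-1-yl]acetate, via alkylzinc bromide 7 (not isolated)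
Conditions: 6, Zn dust, I2 (cat.), DMA, 80 °C; then 5, Pd(dppf)Cl2 (5 mol %), THF, 50 °C
Reagents that add atoms: zinc [Zn] (kept only in 7)
Why: Negishi coupling of an α-halo enone with a primary alkylzinc halide forms C1–C2 under conditions that tolerate the ester, the ketone and the silyl alkyne.

**Step 4**
Reactants: 8 ethyl 2-[(1R)-5-oxo-4-[4-(trimethylsilyl)but-3-yn-1-yl]cyclohept-3-en-1-yl]acetate
Product: 9 2-[(1R)-4-(but-3-yn-1-yl)-5-oxocyclohept-3-en-1-yl]acetic acid
Conditions: LiOH, THF–MeOH–H2O, 0 °C to rt; then 1 M HCl
Reagents that add atoms: water O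
Why: Saponification and base-induced protiodesilylation of the alkynylsilane are run on the conjugated enone, which is the isomer stable to base, so no deprotection is needed later.

**Step 5**
Reactants: 9 2-[(1R)-4-(but-3-yn-1-yl)-5-oxocyclohept-3-en-1-yl]acetic acid
Product: 11 2-[(1S,4R)-4-(but-3-yn-1-yl)-5-oxocyclohept-2-en-1-yl]acetic acid (cis), via dipotassium dienolate 10 (not isolated)
Conditions: KOtBu (2.5 equiv), THF–tBuOH, −20 °C; cannulated into AcOH–THF, −78 °C
Reagents that add atoms: potassium tert-butoxide CC(C)(C)[O-].[K+] (potassium, kept only in 10)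
Why: Deconjugative kinetic α-protonation of the extended dienolate moves the alkene to C5=C6, and with the C7 arm pseudo-equatorial the C8 flap covers the β face, so the proton should enter C1 from the α face and leave the butynyl chain cis to the C7 arm.

**Step 6**
Reactants: 11 2-[(1S,4R)-4-(but-3-yn-1-yl)-5-oxocyclohept-2-en-1-yl]acetic acid
Product: 12 10-oxo-13,14-dinorguai-4(15)-en-12,6α-olide (1αH,5αH,6βH,7αH)
Conditions: [(tBu2(o-biphenyl)P)Au(NCMe)]SbF6 (5 mol %), 4 Å MS, CH2Cl2 (0.01 M), −20 °C to rt
Reagents that add atoms: none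
Why: π-Activation of the terminal alkyne by the cationic monovalent gold centre triggers 5-exo-dig attack of the C5=C6 ring alkene on C4, and because the tether hangs from C1 it reaches only the β face and gives a cyclopropyl gold carbene (C4–C5–C6, carbene at C15); the carboxylic acid then opens the C4–C6 bond by backside attack at C6, and protodeauration of the vinylgold leaves the C4=C15H2 methylene. The closest known reaction type is the gold-catalysed alkoxy- or carboxy-cyclisation of 1,6-enynes, a stereospecific anti addition of carbon and oxygen across the alkene. Ring A closes 5-exo-dig and the lactone 5-exo-tet in one operation from a monocyclic precursor. C5 is controlled by C1 through the tether (H1 and H5 cis) and C6 by inversion at the cyclopropane carbon (oxygen on the α face, trans to C4 and to C11), so only the trans-fused 6α,12-olide can arise from the cis precursor. Closure to a trans-fused five-membered ring, out of reach on a cyclohexene, is accessible here because a twist-chair seven-membered ring accepts the 80–100° C5–C6–C7–C8 torsion that brings the pseudo-equatorial C11–C12 arm under C6. The step needs 5-exo over 6-endo opening and acid over ketone participation: the arm reaches C6 but not C5, attack by the C10 oxygen would create a bridgehead oxocarbenium ion in an 8-oxabicyclo[3.2.1]octane, and the C10 and C11 methylenes, which would compete as alkenes, are deliberately still absent.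

**Step 7**
Reactants: 12 10-oxo-13,14-dinorguai-4(15)-en-12,6α-olide
Product: 13 13-norguaia-4(15),10(14)-dien-12,6α-olide
Conditions: Zn, CH2Br2, TiCl4, THF–CH2Cl2, 0 °C to rt
Reagents that add atoms: dibromomethane BrCBr
Why: Takai–Lombardo methylenation is non-basic and selective for ketones over lactones, so C14 is installed without epimerising the enolisable C1.

**Step 8**
Reactants: 13 13-norguaia-4(15),10(14)-dien-12,6α-olide
Product: 17 (−)-dehydrocostus lactone, via lithium lactone enolate 14 (not isolated), via Mannich base 15 (not isolated), via ammonium iodide 16 (not isolated)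
Conditions: LiN(iPr)2, THF, −78 °C; CH2=NMe2+ I−, −78 °C to rt; MeI, MeOH, rt; aq. NaHCO3, CH2Cl2
Reagents that add atoms: N,N-dimethylmethyleneiminium iodide C=[N+](C)C.[I-]; iodomethane CI (kept only in 16); lithium diisopropylamide [Li+].CC(C)[N-]C(C)C (lithium, kept only in 14)
Why: Mannich reaction of the lactone enolate with Eschenmoser's salt, quaternisation and Hofmann-type elimination is the standard α-methylenation of γ-lactones, and the transient C11 centre is destroyed again.

**Step 9**
Reactants: 17 (−)-dehydrocostus lactone
Product: 18 3-epizaluzanin C (3α-hydroxy)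
Conditions: SeO2 (0.2 equiv), tBuOOH, CH2Cl2, 0 °C to rt
Reagents that add atoms: tert-butyl hydroperoxide CC(C)(C)OO
Why: Selenium dioxide allylic oxidation (ene reaction, then [2,3]-sigmatropic shift) attacks the C4=C15 methylene of strained ring A at C3 from the convex α face, and the new carbinol centre is removed in the next step.

**Step 10**
Reactants: 18 3-epizaluzanin C
Product: 19 dehydrozaluzanin C
Conditions: Dess–Martin periodinane, CH2Cl2, 0 °C to rt
Reagents that add atoms: none
Why: Dess–Martin oxidation converts the allylic alcohol into the α-methylene cyclopentanone under neutral conditions that spare the three exocyclic alkenes.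

**Step 11**
Reactants: 19 dehydrozaluzanin C (two molecules)
Product: 20 spiro-dihydropyran dimer (O3′–C4 and C15′–C15 bonds)
Conditions: 1,1′-bi-2-naphthol (1 equiv), neat film, 50 °C
Reagents that add atoms: none
Why: In this hydrogen-bond-accelerated hetero-Diels–Alder homodimerisation the s-cis O=C3′–C4′=C15′ enone of one molecule adds to the C4=C15 methylene of the other, oxygen bonds to the more substituted C4, and approach on the less hindered faces sets the spiro centre C4.

**Step 12**
Reactants: 20 spiro-dihydropyran dimer
Product: 21 C4-hydroxy 3,3′-diketone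
Conditions: 1 M aq. HCl (cat.), THF, rt
Reagents that add atoms: water O
Why: Acid hydrolysis of the cyclic enol ether (C4′ protonation, hydration at C3′, hemiketal collapse) frees the C3′ ketone and the tertiary C4 alcohol without breaking the C4–O bond, so C4 keeps its configuration.

**Step 13**
Reactants: 21 C4-hydroxy 3,3′-diketone
Product: 22 ainsliadimer A
Conditions: DBU (cat.), CH2Cl2, 0 °C to rt
Reagents that add atoms: none
Why: In this intramolecular aldol addition (5-enolexo-exo-trig) the C3′ ketone enolises towards C4′, and the C15–C15′ tether lets that enolate reach only one face of the C3 ketone, which closes the central cyclopentane and sets C4′ and C3.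

**Compound list**
1 | ethyl 2-(4-oxocyclohexyl)acetate | CCOC(=O)CC1CCC(=O)CC1 | starting material
2 | lithium enolate of 1 | [Li+].CCOC(=O)C[C@H]1CC=C([O-])CC1 | intermediate
3 | ethyl 2-[(1R)-4-(trimethylsilyloxy)cyclohex-3-en-1-yl]acetate | CCOC(=O)C[C@H]1CC=C(O[Si](C)(C)C)CC1 | intermediate
4 | ethyl 2-[7,7-dibromo-6-(trimethylsilyloxy)bicyclo[4.1.0]heptan-3-yl]acetate (side-chain carbon as in 3, both cyclopropane faces) | CCOC(=O)C[C@H]1CC2C(Br)(Br)C2(O[Si](C)(C)C)CC1 | intermediate
5 | ethyl 2-[(1R)-4-bromo-5-oxocyclohept-3-en-1-yl]acetate | CCOC(=O)C[C@H]1CC=C(Br)C(=O)CC1 | intermediate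
6 | (4-bromobut-1-yn-1-yl)trimethylsilane | C[Si](C)(C)C#CCCBr | starting material
7 | [4-(trimethylsilyl)but-3-yn-1-yl]zinc bromide | C[Si](C)(C)C#CCC[Zn]Br | intermediate
8 | ethyl 2-[(1R)-5-oxo-4-[4-(trimethylsilyl)but-3-yn-1-yl]cyclohept-3-en-1-yl]acetate | CCOC(=O)C[C@H]1CC=C(CCC#C[Si](C)(C)C)C(=O)CC1 | intermediate
9 | 2-[(1R)-4-(but-3-yn-1-yl)-5-oxocyclohept-3-en-1-yl]acetic acid | OC(=O)C[C@H]1CC=C(CCC#C)C(=O)CC1 | intermediate
10 | dipotassium dienolate carboxylate of 9 | [K+].[K+].[O-]C(=O)C[C@H]1C=CC(CCC#C)=C([O-])CC1 | intermediate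
11 | 2-[(1S,4R)-4-(but-3-yn-1-yl)-5-oxocyclohept-2-en-1-yl]acetic acid | OC(=O)C[C@H]1C=C[C@@H](CCC#C)C(=O)CC1 | intermediate
12 | 10-oxo-13,14-dinorguai-4(15)-en-12,6α-olide | C1C(=O)O[C@@H]2[C@@H]3[C@@H](CCC3=C)C(=O)CC[C@@H]12 | intermediate
13 | 13-norguaia-4(15),10(14)-dien-12,6α-olide | C1C(=O)O[C@@H]2[C@@H]3[C@@H](CCC3=C)C(=C)CC[C@@H]12 | intermediate
14 | lithium enolate of 13 | [Li+].C1=C([O-])O[C@@H]2[C@@H]3[C@@H](CCC3=C)C(=C)CC[C@@H]12 | intermediate
15 | 13-(dimethylamino)-11,13-dihydrodehydrocostus lactone (C11 not defined) | CN(C)CC1C(=O)O[C@@H]2[C@@H]3[C@@H](CCC3=C)C(=C)CC[C@@H]12 | intermediate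
16 | trimethylammonium iodide of 15 | C[N+](C)(C)CC1C(=O)O[C@@H]2[C@@H]3[C@@H](CCC3=C)C(=C)CC[C@@H]12.[I-] | intermediate
17 | (−)-dehydrocostus lactone | C=C1C(=O)O[C@@H]2[C@@H]3[C@@H](CCC3=C)C(=C)CC[C@@H]12 | intermediate
18 | 3-epizaluzanin C | C=C1C(=O)O[C@@H]2[C@@H]3[C@@H](C[C@@H](O)C3=C)C(=C)CC[C@@H]12 | intermediate
19 | dehydrozaluzanin C | C=C1C(=O)O[C@@H]2[C@@H]3[C@@H](CC(=O)C3=C)C(=C)CC[C@@H]12 | intermediate
20 | spiro-dihydropyran hetero-Diels–Alder dimer | C=C1C(=O)O[C@@H]2[C@@H]3[C@@H](CC(=O)[C@]34CCC5=C(O4)C[C@H]6C(=C)CC[C@H]7C(=C)C(=O)O[C@@H]7[C@@H]56)C(=C)CC[C@@H]12 | intermediate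
21 | C4-hydroxy 3,3′-diketone (C4′ not defined) | C=C1C(=O)O[C@@H]2[C@@H]3[C@@H](CC(=O)[C@]3(O)CCC4C(=O)C[C@H]5C(=C)CC[C@H]6C(=C)C(=O)O[C@@H]6[C@@H]45)C(=C)CC[C@@H]12 | intermediate
22 | ainsliadimer A | C=C1C(=O)O[C@@H]2[C@@H]3[C@@H](C[C@@]4(O)[C@]3(O)CC[C@]43C(=O)C[C@H]4C(=C)CC[C@H]5C(=C)C(=O)O[C@@H]5[C@H]43)C(=C)CC[C@@H]12 | target

Total step count: 13. Longest linear sequence: 13 steps, from 1 to 22; both halves come from the same monomer 19.

**Steps most likely to fail**
1. **Step 6.** Closure of the strained trans-lactone transition state may be slower than proton loss or skeletal rearrangement of the cyclopropyl gold carbene.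
   - The fallback sets out from 11.
   - The same gold complex in wet 1,4-dioxane lets external water attack C6 from the free α face. This is an intermolecular hydroxycyclisation of the 1,6-enyne and gives the 6α-hydroxy acid F1.
   - Catalytic TsOH in benzene then closes the lactone at the acyl carbon. The sequence returns to the route at 12.
2. **Step 5.** Facial selectivity of the protonation at C1 may be poor, and the alkene may slip back into conjugation during the quench.
   - The fallback sets out from 9.
   - Dienolate 10 is trapped with tBuMe2SiCl as the isolable bis-silyl dienol ether F2.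
   - C1 is then set under catalyst control by Brønsted-acid-catalysed asymmetric protonation of the silyl dienol ether, using a chiral BINOL-derived N-triflyl thiophosphoramide with phenol as the proton source.
   - Aqueous work-up frees the acid, and the sequence returns at 11.
3. **Step 7.** Enolisation of the C10 ketone by the zinc–titanium reagent may epimerise C1, or attack on the lactone carbonyl may erode chemoselectivity.
   - The fallback sets out from 12.
   - KN(SiMe3)2 and the Comins reagent at −78 °C give the C9-enol triflate F3.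
   - Negishi coupling with Me3SiCH2ZnCl and Pd(PPh3)4 gives the allylsilane F4.
   - Protodesilylation with CF3CO2H in CH2Cl2 at −20 °C protonates C9 and moves the alkene into the exocyclic C10=C14 position. The sequence returns at 13.

**Further compounds**
F1 | step 6 | 2-[6α-hydroxy-10-oxo-14-norguai-4(15)-en-7-yl]acetic acid (1αH,5αH,6βH,7αH) | OC(=O)C[C@@H]1CCC(=O)[C@@H]2CCC(=C)[C@@H]2[C@H]1O
F2 | step 5 | tert-butyldimethylsilyl 2-[(1S)-4-(but-3-yn-1-yl)-5-(tert-butyldimethylsilyloxy)cyclohepta-2,4-dien-1-yl]acetate | CC(C)(C)[Si](C)(C)OC(=O)C[C@H]1C=CC(CCC#C)=C(O[Si](C)(C)C(C)(C)C)CC1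
F3 | step 7 | 10-(trifluoromethylsulfonyloxy)-13,14-dinorguaia-4(15),9-dien-12,6α-olide | C1C(=O)O[C@@H]2[C@@H]3[C@@H](CCC3=C)C(OS(=O)(=O)C(F)(F)F)=CC[C@@H]12
F4 | step 7 | 14-(trimethylsilyl)-13-norguaia-4(15),9-dien-12,6α-olide | C1C(=O)O[C@@H]2[C@@H]3[C@@H](CCC3=C)C(C[Si](C)(C)C)=CC[C@@H]12
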